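(The rate constants were chosen freely.)

A small charge of X standing in a stirred flask fades into Q, and these four flasks differ in when their X is born.

    L + D ⇌ L.D, settled at all times (K1 = 1.2 L mol⁻¹)
    X → Q (k2 = 0.19 min⁻¹)
    L + Z → X + D (k3 = 7.1 L mol⁻¹ min⁻¹)
    L + X → L.X (k4 = 0.012 L mol⁻¹ min⁻¹)

in all of them: time 25 min
- cedar: L 0.50 M; Z 0.490 M; everything together at the start
- larch: L 0.50 M (fed, over 15 min); Z 0.490 M; all else is in the flask from the start; the feed brings no volume worth counting
- birch: L 0.50 M (in portions, 3, over 15 min); Z 0.490 M; first portion at the start, last at 15 min
- elm: L 0.50 M; Z 0.490 M (fed, over 15 min); all else is in the flask from the start; the feed brings no volume worth counting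

- the flask with the highest amount of X, in percent of the L charged ("all alike" if they lie within 1.5 percentage points) (cedar / larch / birch / elm / all alike)
- final X, as a percentage of the L charged, in cedar
- final X, as a percentage of the L charged, in larch
- final X, as a percentage of the L charged, in birch
- final X, as a percentage of the L charged, in elm

- percentages count the L that a species holds: one L.X counts as two
- D is meant together with its L.D
- run time (cedar): 25 min

X goes to Q with a lifetime, the reciprocal of that step's constant, of 5.26 min. The loss to L.X at the whole charge of L runs at 0.00600 min⁻¹, far slower than the 0.190 min⁻¹ of that step, so it is dropped. L meets Z at 3.48 min⁻¹, far faster, so X is taken as born when L and Z come together. A share of X of a given age survives as e to the minus age over lifetime.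

The reckoning has one row per flask: X standing at the last arrival, then its share surviving to 25 min, then the end.

- cedar: 98.0% at the start; 0.865% survives; end 0.848%.
- birch: 43.3% at 15 min; 15.0% survives; end 6.47%.
- larch: 33.1% at 15 min; 15.0% survives; end 4.94%.
- elm: 32.4% at 15 min; 15.0% survives; end 4.85%.

The cedar row is short: its X is the oldest. The birch row took two rounds. Its last portion by itself gives 4.99%, and putting the earlier portions back in, each faded by its age, gives the figure shown. The larch and elm rows are feed rate times lifetime, short of that level by the part not yet built up. So birch comes out highest.

The forecast names birch, with 1.6% in cedar, 6.8% in larch, 8.5% in birch and 6.5% in elm, on the ground that “Birch's last portion delivers a fresh burst”.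

The simulation puts birch highest: cedar 1.51%, larch 6.72%, birch 8.38%, elm 6.77%. The cedar result lies 0.66 percentage points above its row, the birch result 1.9 points above its own. Cedar held 11.6% of X at 12.5 min, and the lifetime carries that to 1.08% at 25 min; the remainder of the cedar figure is younger X.

A neighbour of cedar charged with 0.12 M of Z has its X born at the start, and the lifetime gives 0.208% of the L charged. The computed value is 0.201%, with Z, the limiting reagent there, at 0%.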